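## Plan

- **Cuts, in retrosynthetic order:** the C8–O ester bond (made with inversion at C8); the two γ-lactone bonds C7–C11 and O–C6 together; the C6=C7 bond of a ring diene; the furanone O–C3 bond; the C1–C2 bond between a sugar-derived Weinreb amide and a dienyne.
- **Enabling feature:** the lactone carbon C6 is allylic to C4=C5, which is conjugated with the furanone ring (O, C3, C2, C1, C10). The lactone is therefore the formal adduct of 2-bromoacrylic acid across the C6=C7 end of a C4=C5–C6=C7 ring diene, and its cis fusion is what a syn carbopalladation followed by C–O closure on the palladium-bearing face delivers.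
- **Forward order:** open-chain amide from the sugar lactone; ynone; furanone ring; oxygen-bridged ten-membered carbocycle (nine-membered oxacycle) by ring-closing metathesis; γ-lactone ring by palladium annulation; ester; deprotection.
- **Stereochemistry:** C10, C9 and C8 (with the C10 methyl) are bought as C2, C3 and C4 of 2-C-methyl-D-ribono-1,4-lactone (sugar C1–C5 become C1, C10, C9, C8, C7). The 4Z alkene comes from (Z)-3-methylpent-2-en-4-yn-1-ol and 6Z from the ring. C7 and C6 are set together in the annulation, on the face anti to the C8 and C9 silyloxy groups. C8 is bought with the opposite configuration, serves as this control element, and is inverted when the methacrylate is installed.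

Key step: step 12

Numbering: germacrane numbering of the target is used throughout (C1 ketone, C2=C3 furanone alkene, C4=C5, C6 lactone O-carbon, C7 ring fusion, C8 ester carbon, C9 carbinol, C10 quaternary carbon, C11–C13 lactone carbons).

Assumption: in the bridged diene 14 the two silyl ethers (C8, C9) and the ether bridge are taken to lie on one face of the C6=C7 bond, so that the annulation occurs on the opposite face, which carries the C10 methyl; this has not been modelled.

## Route

Step 1
Reactants: 1 2-C-methyl-D-ribono-1,4-lactone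
Product: 2 3,5-di-O-(tert-butyldimethylsilyl)-2-C-methyl-D-ribono-1,4-lactone
Conditions: TBSCl (2.5 equiv), imidazole, DMF, rt
Reagents that add atoms: tert-butyldimethylsilyl chloride, CC(C)(C)[Si](C)(C)Cl
Why: Silyl ether formation with TBSCl/imidazole should take the primary and the secondary hydroxyl and leave the hindered tertiary hydroxyl (the later furanone oxygen) free.

Step 2
Reactants: 2 3,5-di-O-(tert-butyldimethylsilyl)-2-C-methyl-D-ribono-1,4-lactone
Product: 3 3-O-(tert-butyldimethylsilyl)-2-C-methyl-D-ribono-1,4-lactone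
Conditions: HF·pyridine, pyridine, THF, 0 °C
Reagents that add atoms: none
Why: Selective silyl ether cleavage, since buffered HF·pyridine should remove the primary TBS ether much faster than the hindered secondary one.

Step 3
Reactants: 3 3-O-(tert-butyldimethylsilyl)-2-C-methyl-D-ribono-1,4-lactone
Product: 4 (2S,3R,4R)-3-(tert-butyldimethylsilyloxy)-4-hydroxy-4-methyl-5-oxooxolane-2-carbaldehyde
Conditions: Dess–Martin periodinane, NaHCO3, CH2Cl2, 0 °C to rt
Reagents that add atoms: none
Why: Dess–Martin oxidation of the primary alcohol under buffered conditions should not touch the tertiary alcohol or the lactone and should not epimerise the α-alkoxy aldehyde.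

Step 4
Reactants: 4 (2S,3R,4R)-3-(tert-butyldimethylsilyloxy)-4-hydroxy-4-methyl-5-oxooxolane-2-carbaldehyde
Product: 5 (3R,4R,5R)-4-(tert-butyldimethylsilyloxy)-5-ethenyl-3-hydroxy-3-methyloxolan-2-one
Conditions: Ph3PCH3Br, KN(SiMe3)2 (2.2 equiv of ylide), THF, −78 to 0 °C
Reagents that add atoms: methyltriphenylphosphonium bromide, C[P+](c1ccccc1)(c1ccccc1)c1ccccc1.[Br-]
Why: Wittig methylenation at low temperature, with excess ylide to cover the tertiary alkoxide, should install the C7 vinyl group without attacking the lactone or epimerising C8.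

Step 5
Reactants: 5 (3R,4R,5R)-4-(tert-butyldimethylsilyloxy)-5-ethenyl-3-hydroxy-3-methyloxolan-2-one
Product: 6 (2R,3R,4R)-3-(tert-butyldimethylsilyloxy)-2,4-dihydroxy-N-methoxy-N,2-dimethylhex-5-enamide
Conditions: MeNH(OMe)·HCl, i-PrMgCl, THF, −20 to 0 °C
Reagents that add atoms: N,O-dimethylhydroxylamine hydrochloride, CNOC.Cl
Why: Weinreb aminolysis of the γ-lactone by the magnesium amide should open the ring to the acyclic amide and free the C8 hydroxyl without touching a stereocentre.

Step 6
Reactants: 6 (2R,3R,4R)-3-(tert-butyldimethylsilyloxy)-2,4-dihydroxy-N-methoxy-N,2-dimethylhex-5-enamide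
Product: 7 (2R,3R,4R)-3-(tert-butyldimethylsilyloxy)-2-hydroxy-N-methoxy-N,2-dimethyl-4-(triethylsilyloxy)hex-5-enamide
Conditions: TESCl, imidazole, CH2Cl2, 0 °C
Reagents that add atoms: chlorotriethylsilane, CC[Si](Cl)(CC)CC
Why: Silylation should be selective for the secondary allylic alcohol over the tertiary one, which blocks relactonisation and places a bulky group on C8 for the later face control.

Step 7
Reactants: 8 (Z)-3-methylpent-2-en-4-yn-1-ol
Product: 9 (Z)-3-methylpent-2-en-4-ynal
Conditions: MnO2, CH2Cl2, rt
Reagents that add atoms: none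
Why: Allylic oxidation with MnO2 should give the enal with the Z geometry retained.

Step 8
Reactants: 9 (Z)-3-methylpent-2-en-4-ynal
Product: 10 (Z)-3-methylhexa-3,5-dien-1-yne
Conditions: Ph3PCH3Br, KN(SiMe3)2, Et2O, −78 to 0 °C; product kept as a solution (volatile)
Reagents that add atoms: methyltriphenylphosphonium bromide, C[P+](c1ccccc1)(c1ccccc1)c1ccccc1.[Br-]
Why: Wittig methylenation of the enal should give the dienyne with the trisubstituted Z alkene untouched, the ylide being too weak a base to remove the alkyne proton.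

Step 9
Reactants: 10 (Z)-3-methylhexa-3,5-dien-1-yne; 7 (2R,3R,4R)-3-(tert-butyldimethylsilyloxy)-2-hydroxy-N-methoxy-N,2-dimethyl-4-(triethylsilyloxy)hex-5-enamide
Product: 12 (3R,4R,5R,9Z)-4-(tert-butyldimethylsilyloxy)-5-hydroxy-5,9-dimethyl-3-(triethylsilyloxy)dodeca-1,9,11-trien-7-yn-6-one, via lithium acetylide 11 (not isolated)
Conditions: 10 (3.0 equiv), n-BuLi (2.8 equiv), THF, −78 °C; then 7, −78 to −20 °C; aq. NH4Cl
Reagents that add atoms: none
Why: Acetylide addition to the Weinreb amide should stop at the ketone through the chelated tetrahedral adduct, one equivalent of acetylide being spent on the tertiary hydroxyl.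

Step 10
Reactants: 12 (3R,4R,5R,9Z)-4-(tert-butyldimethylsilyloxy)-5-hydroxy-5,9-dimethyl-3-(triethylsilyloxy)dodeca-1,9,11-trien-7-yn-6-one
Product: 13 (2R)-2-[(1R,2R)-1-(tert-butyldimethylsilyloxy)-2-(triethylsilyloxy)but-3-en-1-yl]-2-methyl-5-[(2Z)-penta-2,4-dien-2-yl]furan-3(2H)-one
Conditions: (4-CF3C6H4)3PAuCl (5 mol%), AgOTf (5 mol%), toluene, rt
Reagents that add atoms: none
Why: Gold-catalysed 5-endo-dig hydroalkoxylation of the α'-hydroxy ynone (tertiary hydroxyl onto the activated alkyne carbon C3) should give the 3(2H)-furanone with C10 unchanged, the C9 oxygen being silylated and unable to compete.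

Step 11
Reactants: 13 (2R)-2-[(1R,2R)-1-(tert-butyldimethylsilyloxy)-2-(triethylsilyloxy)but-3-en-1-yl]-2-methyl-5-[(2Z)-penta-2,4-dien-2-yl]furan-3(2H)-one
Product: 14 oxygen-bridged trienone (4Z,6Z,8R,9R,10R; 8-OTES, 9-OTBS)
Conditions: second-generation Hoveyda–Grubbs catalyst, (H2IMes)Cl2Ru=CH(2-i-PrOC6H4) (10 mol%), ClCH2CH2Cl (1 mM), 60 °C
Reagents that add atoms: none
Why: Ring-closing metathesis between the diene terminus and the allylic vinyl group should close the nine-membered oxacycle as the ring-Z C6=C7 alkene with loss of ethene, the trisubstituted C4=C5 bond conjugated with the furanone staying out of the reaction.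

Step 12
Reactants: 14 oxygen-bridged trienone (4Z,6Z,8R,9R,10R; 8-OTES, 9-OTBS); 15 2-bromoprop-2-enoic acid
Product: 17 cis-fused α-methylene-γ-lactone (8-epi; 8-OTES, 9-OTBS), via oxapalladacycle 16 (not isolated)
Conditions: Pd(OAc)2 (10 mol%), P(2-furyl)3 (20 mol%), Ag2CO3 (1.2 equiv), MeCN, 60 °C; 15 (2 equiv) added slowly
Reagents that add atoms: none
Why: Zerovalent palladium (from Pd(OAc)2 and the phosphine) inserts into the C–Br bond of 15, the α-carboxyvinylpalladium species adds syn across C6=C7 with C11 going to the diene terminus C7, and the resulting allylpalladium (C6–C5–C4), held as the carboxylate chelate 16, forms the C6–O bond and releases zerovalent palladium. The closest known reaction type is the Larock heteroannulation of 1,3-dienes, cyclic ones included, by vinylic or aryl halides that carry a carboxylic acid. The γ-lactone ring is closed by 5-exo attack of the carboxylate oxygen on the allyl terminus C6, the C5=C4 bond staying outside the new ring and in conjugation with the furanone. C7 is set by approach of the vinylpalladium to the face of C6=C7 anti to the 8-OTES and 9-OTBS groups; C6 is set relative to C7 because palladium and C11 arrive on the same face and, in the halide-free medium, the oxygen is delivered to C6 from the palladium-bearing face, which gives the cis ring fusion. The step needs site and regioselectivity for C7 and C6 over C4 and over the furanone alkene, secured by C7 being the only unhindered diene terminus and by closure at C6 being the five-membered, conjugation-restoring mode; Heck-type β-hydride loss is disfavoured because H7 lies anti to palladium in the ring.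

Step 13
Reactants: 17 cis-fused α-methylene-γ-lactone (8-epi; 8-OTES, 9-OTBS)
Product: 18 8-epi alcohol (8-OH, 9-OTBS)
Conditions: HF·pyridine, pyridine, THF, 0 °C
Reagents that add atoms: none
Why: Selective silyl ether cleavage, since the TES ether should fall under buffered fluoride conditions that leave the hindered TBS ether at C9 (next to the quaternary C10) and the α-methylene lactone intact.

Step 14
Reactants: 18 8-epi alcohol (8-OH, 9-OTBS)
Product: 19 9-O-(tert-butyldimethylsilyl) derivative of the target
Conditions: methacrylic acid, PPh3, DIAD, toluene, 0 °C to rt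
Reagents that add atoms: methacrylic acid, CC(=C)C(=O)O
Why: Mitsunobu esterification, in which SN2 displacement of the C8 oxyphosphonium by methacrylate should invert C8 to the configuration of the target and install the ester in the same operation, C9 being protected.

Step 15
Reactants: 19 9-O-(tert-butyldimethylsilyl) derivative of the target
Product: 20 CNP0252578.4
Conditions: HF·pyridine, THF, 0 °C to rt
Reagents that add atoms: none
Why: Fluoride-mediated desilylation under non-basic conditions should free the C9 hydroxyl without acyl migration from O8 or opening of the lactone.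

## Compound list

1 | 2-C-methyl-D-ribono-1,4-lactone | C[C@@]1(O)[C@H](O)[C@@H](CO)OC1=O | starting material
2 | 3,5-di-O-(tert-butyldimethylsilyl)-2-C-methyl-D-ribono-1,4-lactone | C[C@@]1(O)[C@H](O[Si](C)(C)C(C)(C)C)[C@@H](CO[Si](C)(C)C(C)(C)C)OC1=O | intermediate
3 | 3-O-(tert-butyldimethylsilyl)-2-C-methyl-D-ribono-1,4-lactone | C[C@@]1(O)[C@H](O[Si](C)(C)C(C)(C)C)[C@@H](CO)OC1=O | intermediate
4 | (2S,3R,4R)-3-(tert-butyldimethylsilyloxy)-4-hydroxy-4-methyl-5-oxooxolane-2-carbaldehyde | C[C@@]1(O)[C@H](O[Si](C)(C)C(C)(C)C)[C@@H](C=O)OC1=O | intermediate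
5 | (3R,4R,5R)-4-(tert-butyldimethylsilyloxy)-5-ethenyl-3-hydroxy-3-methyloxolan-2-one | C[C@@]1(O)[C@H](O[Si](C)(C)C(C)(C)C)[C@@H](C=C)OC1=O | intermediate
6 | (2R,3R,4R)-3-(tert-butyldimethylsilyloxy)-2,4-dihydroxy-N-methoxy-N,2-dimethylhex-5-enamide | CON(C)C(=O)[C@](C)(O)[C@H](O[Si](C)(C)C(C)(C)C)[C@H](O)C=C | intermediate
7 | (2R,3R,4R)-3-(tert-butyldimethylsilyloxy)-2-hydroxy-N-methoxy-N,2-dimethyl-4-(triethylsilyloxy)hex-5-enamide | CON(C)C(=O)[C@](C)(O)[C@H](O[Si](C)(C)C(C)(C)C)[C@H](O[Si](CC)(CC)CC)C=C | intermediate
8 | (Z)-3-methylpent-2-en-4-yn-1-ol | C#C/C(C)=C\CO | starting material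
9 | (Z)-3-methylpent-2-en-4-ynal | C#C/C(C)=C\C=O | intermediate
10 | (Z)-3-methylhexa-3,5-dien-1-yne | C#C/C(C)=C\C=C | intermediate
11 | lithium (Z)-3-methylhexa-3,5-dien-1-yn-1-ide | [Li]C#C/C(C)=C\C=C | intermediate
12 | (3R,4R,5R,9Z)-4-(tert-butyldimethylsilyloxy)-5-hydroxy-5,9-dimethyl-3-(triethylsilyloxy)dodeca-1,9,11-trien-7-yn-6-one | C=C/C=C(/C)C#CC(=O)[C@](C)(O)[C@H](O[Si](C)(C)C(C)(C)C)[C@H](O[Si](CC)(CC)CC)C=C | intermediate
13 | (2R)-2-[(1R,2R)-1-(tert-butyldimethylsilyloxy)-2-(triethylsilyloxy)but-3-en-1-yl]-2-methyl-5-[(2Z)-penta-2,4-dien-2-yl]furan-3(2H)-one | C=C/C=C(/C)C1=CC(=O)[C@](C)(O1)[C@H](O[Si](C)(C)C(C)(C)C)[C@H](O[Si](CC)(CC)CC)C=C | intermediate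
14 | oxygen-bridged trienone: (4Z,6Z,8R,9R,10R)-9-(tert-butyldimethylsilyloxy)-8-(triethylsilyloxy)-3,10-epoxy-11,12,13-trinorgermacra-2,4,6-trien-1-one | CC[Si](CC)(CC)O[C@@H]1/C=C\C=C(\C)C2=CC(=O)[C@](C)(O2)[C@@H]1O[Si](C)(C)C(C)(C)C | intermediate
15 | 2-bromoprop-2-enoic acid | C=C(Br)C(=O)O | starting material
16 | oxapalladacycle: C6-bound allylpalladium carboxylate formed after carbopalladation of 14 (phosphine ligands omitted) | CC[Si](CC)(CC)O[C@@H]1[C@H]2C(=C)C(=O)O[Pd][C@H]2/C=C(/C)C2=CC(=O)[C@](C)(O2)[C@@H]1O[Si](C)(C)C(C)(C)C | intermediate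
17 | cis-fused α-methylene-γ-lactone: the target skeleton with the opposite configuration at C8, OTES at C8 in place of the ester and OTBS at C9 | CC[Si](CC)(CC)O[C@@H]1[C@H]2C(=C)C(=O)O[C@H]2/C=C(/C)C2=CC(=O)[C@](C)(O2)[C@@H]1O[Si](C)(C)C(C)(C)C | intermediate
18 | 8-epi alcohol: as 17 with free hydroxyl at C8 | O[C@@H]1[C@H]2C(=C)C(=O)O[C@H]2/C=C(/C)C2=CC(=O)[C@](C)(O2)[C@@H]1O[Si](C)(C)C(C)(C)C | intermediate
19 | 9-O-(tert-butyldimethylsilyl) derivative of the target (6S,7S,8S,9R,10R) | C=C(C)C(=O)O[C@H]1[C@H]2C(=C)C(=O)O[C@H]2/C=C(/C)C2=CC(=O)[C@](C)(O2)[C@@H]1O[Si](C)(C)C(C)(C)C | intermediate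
20 | CNP0252578.4 (6S,7S,8S,9R,10R; 4Z) | C=C(C)C(=O)O[C@H]1[C@H]2C(=C)C(=O)O[C@H]2/C=C(/C)C2=CC(=O)[C@](C)(O2)[C@@H]1O | target

## Summary and risks

Total step count: 15. Longest linear sequence: 13 steps (steps 1–6 and 9–15, from 1).

Steps most likely to fail:

**Step 12.** The vinylpalladium species may be consumed by self-coupling or by a further Heck reaction with the α-methylene group of the product before it inserts into the hindered ring diene. The allylpalladium intermediate may also close from the face opposite to palladium, which would give the trans-fused lactone.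

**Step 11.** The ruthenium carbene may form only at the unhindered diene terminus, rest there as a conjugated vinylcarbene and be lost to dimerisation, so that the hindered allylic-ether alkene at C7 is never engaged. The fallback sets out from 4 and comes back at 14, using a relay tether. Aldehyde 4 is treated with the ylide from (hex-5-en-1-yl)triphenylphosphonium bromide (KN(SiMe3)2, THF, −78 °C) to give the relay lactone F1. This is carried through the operations of steps 5, 6, 9 and 10 to the relay Weinreb amide F2, the relay TES ether F3, the relay ynone F4 and the relay furanone F5. With the same ruthenium catalyst the carbene loads at the terminal alkene of the tether, expels cyclopentene and is thereby placed on C7, from where ring closure onto the diene terminus gives 14.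

**Step 14.** SN2 displacement at the hindered C8 oxyphosphonium may be slow, so that elimination or participation of the lactone carbonyl (retention, or transfer of the lactone to O8) takes over. The fallback sets out from 18 and comes back at 20. HF·pyridine in THF removes the TBS group to give the cis-diol F6. Sulfuryl chloride and Et3N in CH2Cl2 at −78 °C convert it into the 8,9-cyclic sulfate F7. Caesium methacrylate in DMF opens the sulfate at C8 with inversion (C9 is neopentyl-like and shielded) to the sulfate monoester F8, which is not isolated. Catalytic H2SO4 in wet THF hydrolyses it to 20.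

## Further compounds

F1 | step 11 | relay lactone: (3R,4R,5R)-4-(tert-butyldimethylsilyloxy)-5-[(1Z)-hepta-1,6-dien-1-yl]-3-hydroxy-3-methyloxolan-2-one | C[C@@]1(O)[C@H](O[Si](C)(C)C(C)(C)C)[C@@H](/C=C\CCCC=C)OC1=O
F2 | step 11 | relay Weinreb amide (as 6 with the (1Z)-hepta-1,6-dienyl group in place of vinyl) | CON(C)C(=O)[C@](C)(O)[C@H](O[Si](C)(C)C(C)(C)C)[C@H](O)/C=C\CCCC=C
F3 | step 11 | relay TES ether (as 7 with the (1Z)-hepta-1,6-dienyl group in place of vinyl) | CON(C)C(=O)[C@](C)(O)[C@H](O[Si](C)(C)C(C)(C)C)[C@H](O[Si](CC)(CC)CC)/C=C\CCCC=C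
F4 | step 11 | relay ynone (as 12 with the (1Z)-hepta-1,6-dienyl group in place of vinyl) | C=C/C=C(/C)C#CC(=O)[C@](C)(O)[C@H](O[Si](C)(C)C(C)(C)C)[C@H](O[Si](CC)(CC)CC)/C=C\CCCC=C
F5 | step 11 | relay furanone (as 13 with the (1Z)-hepta-1,6-dienyl group in place of vinyl) | C=C/C=C(/C)C1=CC(=O)[C@](C)(O1)[C@H](O[Si](C)(C)C(C)(C)C)[C@H](O[Si](CC)(CC)CC)/C=C\CCCC=C
F6 | step 14 | cis-8,9-diol (as 18 with free hydroxyl at C9) | O[C@@H]1[C@H]2C(=C)C(=O)O[C@H]2/C=C(/C)C2=CC(=O)[C@](C)(O2)[C@@H]1O
F7 | step 14 | 8,9-cyclic sulfate of F6 | O=S1(=O)O[C@@H]2[C@H]3C(=C)C(=O)O[C@H]3/C=C(/C)C4=CC(=O)[C@](C)(O4)[C@@H]2O1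
F8 | step 14 | caesium 9-O-sulfate of the target | C=C(C)C(=O)O[C@H]1[C@H]2C(=C)C(=O)O[C@H]2/C=C(/C)C2=CC(=O)[C@](C)(O2)[C@@H]1OS(=O)(=O)[O-].[Cs+]
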